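Chain atoms run from the carboxyl carbon C1 to C9; furan atoms carry primes. Everything rests on cutting the bond between furan C3′ and the stereocentre C5. C5 lies β to C7, the future prenyl CH, so with C7 held as an amide carbonyl the C5=C6 bond becomes an acceptor for a furan-3-yl nucleophile. One conjugate addition catalysed by Rh(acac)(C2H4)2/(R)-BINAP joins the two halves, forms C3′–C5 and sets C5 as S; C3 (R) is bought in. The precursors are a 5-aryl-furan-3-yl pinacol boronate with the hydroquinone masked as two MOM ethers, and an E-configured Weinreb enamide carrying the methyl ester and the C3 methyl group.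

Key step: step 7

Remark: the target is (3R,5S)-5-[5-(2,5-dihydroxyphenyl)furan-3-yl]-3,8-dimethylnon-7-enoic acid; the ligand enantiomer is assigned from the accepted quadrant model for rhodium–BINAP additions to E-configured acyclic acceptors, and the (R)-half-ester and 2,4-dibromofuran are taken as purchasable.

Step 1
Reactants: 1 (3R)-5-methoxy-3-methyl-5-oxopentanoic acid (methyl hydrogen (R)-3-methylglutarate)
Product: 2 methyl (3R)-5-hydroxy-3-methylpentanoate
Conditions: BH3·SMe2, THF, 0 °C to rt; MeOH quench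
Reagents that add atoms: none
Why: Chemoselective borane reduction, in which a free carboxylic acid reacts much faster than a methyl ester, so only the acid terminus becomes the primary alcohol and C3 is untouched; the product is used promptly to forestall lactonisation.

Step 2
Reactants: 2 methyl (3R)-5-hydroxy-3-methylpentanoate
Product: 3 methyl (3R)-3-methyl-5-oxopentanoate
Conditions: TEMPO (cat.), PhI(OAc)2, CH2Cl2, rt
Reagents that add atoms: none
Why: TEMPO/PhI(OAc)2 oxidation (oxoammonium-mediated) stops at the aldehyde under nearly neutral conditions that leave the ester and the β-stereocentre alone.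

Step 3
Reactants: 3 methyl (3R)-3-methyl-5-oxopentanoate; 4 diethyl {2-[methoxy(methyl)amino]-2-oxoethyl}phosphonate
Product: 5 methyl (3R,5E)-7-[methoxy(methyl)amino]-3-methyl-7-oxohept-5-enoate
Conditions: LiCl, DBU, MeCN, 0 °C to rt
Reagents that add atoms: none
Why: Horner–Wadsworth–Emmons olefination under Masamune–Roush conditions, where the stabilised amide phosphonate gives the E-alkene and the mild amine base spares the ester; the aldehyde has no α-stereocentre to lose.

Step 4
Reactants: 6 2-bromobenzene-1,4-diol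
Product: 7 2-bromo-1,4-bis(methoxymethoxy)benzene
Conditions: MOMCl, i-Pr2NEt, CH2Cl2, 0 °C to rt
Reagents that add atoms: chloromethyl methyl ether, COCCl
Why: O-Alkylation of both phenols with the reactive α-chloro ether (MOM protection) gives acetal ethers that tolerate the organolithium, palladium, rhodium, hydride and ylide chemistry ahead.

Step 5
Reactants: 7 2-bromo-1,4-bis(methoxymethoxy)benzene; 8 2,4-dibromofuran
Product: 11 4-bromo-2-[2,5-bis(methoxymethoxy)phenyl]furan, via aryllithium 9 (not isolated), via arylzinc chloride 10 (not isolated)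
Conditions: n-BuLi, THF, −78 °C; ZnCl2, −78 °C to rt; then 8, Pd(PPh3)4 (cat.), rt to 50 °C
Reagents that add atoms: none
Why: Bromine–lithium exchange, transmetalation to zinc and Negishi cross-coupling, in which zerovalent palladium inserts preferentially into the C2–Br bond next to the furan oxygen (as in site-selective couplings of related dihalo furans and thiophenes), so the β-bromide survives for the next step.

Step 6
Reactants: 11 4-bromo-2-[2,5-bis(methoxymethoxy)phenyl]furan
Product: 12 2-{5-[2,5-bis(methoxymethoxy)phenyl]furan-3-yl}-4,4,5,5-tetramethyl-1,3,2-dioxaborolane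
Conditions: B2pin2, Pd(dppf)Cl2 (cat.), KOAc, 1,4-dioxane, 90 °C
Reagents that add atoms: bis(pinacolato)diboron, CC1(C)OB(OC1(C)C)B1OC(C)(C)C(C)(C)O1
Why: Miyaura borylation, where the weak acetate base allows transmetalation of the diboron reagent but not Suzuki coupling of the product, and the pinacol ester can be purified and stored.

Step 7
Reactants: 12 2-{5-[2,5-bis(methoxymethoxy)phenyl]furan-3-yl}-4,4,5,5-tetramethyl-1,3,2-dioxaborolane; 5 methyl (3R,5E)-7-[methoxy(methyl)amino]-3-methyl-7-oxohept-5-enoate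
Product: 13 methyl (3R,5S)-5-{5-[2,5-bis(methoxymethoxy)phenyl]furan-3-yl}-7-[methoxy(methyl)amino]-3-methyl-7-oxoheptanoate
Conditions: Rh(acac)(C2H4)2 (5 mol %), (R)-BINAP (6 mol %), K2CO3 (0.5 equiv), 1,4-dioxane/H2O (6:1), 90 °C; 12 in 1.5-fold excess
Reagents that add atoms: none
Why: Hayashi–Miyaura asymmetric 1,4-addition, for which additions of aryl- and heteroarylboron reagents to E-configured unsaturated esters, amides and Weinreb amides under rhodium/BINAP or rhodium/diene catalysis are the closest known cases. A hydroxo–rhodium/(R)-BINAP complex (monovalent rhodium) formed in the aqueous base takes the furyl group from boron, the furyl–rhodium bond adds syn across C5=C6 with carbon delivered to C5, and water protonates the resulting rhodium enolate at C6, returning the hydroxo complex. No ring is closed; one C–C bond (furan C3′–C5) and one stereocentre are formed. C5 is set by the ligand: (R)-BINAP leaves open the quadrant that binds the C6 re face of the E-acceptor, so the furyl group enters on the C5 si face and C5 becomes S, while the remote C3 methyl group should exert little bias. The step needs 1,4- rather than 1,2-addition, enantioface control and survival of the boronate: the soft organorhodium nucleophile and the defined E geometry secure the first two, boron on a furan β-carbon is much less prone to protodeboronation than on an α-carbon, and the MOM ethers remove acidic phenol protons. The limited amount of carbonate keeps the methyl ester intact.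

Step 8
Reactants: 13 methyl (3R,5S)-5-{5-[2,5-bis(methoxymethoxy)phenyl]furan-3-yl}-7-[methoxy(methyl)amino]-3-methyl-7-oxoheptanoate
Product: 15 methyl (3R,5S)-5-{5-[2,5-bis(methoxymethoxy)phenyl]furan-3-yl}-3-methyl-7-oxoheptanoate, via zirconocene hemiaminal 14 (not isolated)
Conditions: Cp2Zr(H)Cl, THF, rt; aqueous work-up
Reagents that add atoms: none
Why: Amide reduction with the Schwartz reagent Cp2Zr(H)Cl, in which hydride adds to the amide carbonyl to give a zirconium-bound hemiaminal that releases the aldehyde only on work-up, so over-reduction is avoided and the methyl ester, which this reagent does not reduce, stays intact.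

Step 9
Reactants: 15 methyl (3R,5S)-5-{5-[2,5-bis(methoxymethoxy)phenyl]furan-3-yl}-3-methyl-7-oxoheptanoate
Product: 16 methyl (3R,5S)-5-{5-[2,5-bis(methoxymethoxy)phenyl]furan-3-yl}-3,8-dimethylnon-7-enoate
Conditions: i-PrPPh3I, n-BuLi, THF, 0 °C; then 15, −78 °C to rt
Reagents that add atoms: isopropyltriphenylphosphonium iodide, CC(C)[P+](c1ccccc1)(c1ccccc1)c1ccccc1.[I-]
Why: Wittig olefination with the non-stabilised isopropylidene ylide, which attacks the aldehyde far faster than the ester at low temperature; the new alkene has no geometry to control and C5, being β to the carbonyl, cannot epimerise.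

Step 10
Reactants: 16 methyl (3R,5S)-5-{5-[2,5-bis(methoxymethoxy)phenyl]furan-3-yl}-3,8-dimethylnon-7-enoate
Product: 18 (3R,5S)-5-{5-[2,5-bis(methoxymethoxy)phenyl]furan-3-yl}-3,8-dimethylnon-7-enoic acid, via lithium carboxylate 17 (not isolated)
Conditions: LiOH, THF/MeOH/H2O, rt; then cold dilute HCl to pH 4
Reagents that add atoms: lithium hydroxide, [Li+].[OH-]
Why: Ester saponification by hydroxide, to which MOM ethers, furan and alkene are inert; with the hydroquinone still masked, the basic medium cannot cause air oxidation.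

Step 11
Reactants: 18 (3R,5S)-5-{5-[2,5-bis(methoxymethoxy)phenyl]furan-3-yl}-3,8-dimethylnon-7-enoic acid
Product: 20 (3R,5S)-5-[5-(2,5-dihydroxyphenyl)furan-3-yl]-3,8-dimethylnon-7-enoic acid, via tris(trimethylsilyl) derivative 19 (not isolated)
Conditions: TMSOTf, 2,2'-bipyridyl, MeCN, 0 °C to rt; then H2O; degassed solvents under argon
Reagents that add atoms: none
Why: Silyl triflate/2,2'-bipyridyl cleavage of aromatic MOM ethers, in which silicon is transferred to the phenolic oxygen while the pyridine nitrogen captures the methoxymethyl unit, so no free protic acid or oxocarbenium ion meets the prenyl alkene or the furan, and water then hydrolyses the silyl ethers and the transient silyl ester.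

Compound list
1 | (3R)-5-methoxy-3-methyl-5-oxopentanoic acid (methyl hydrogen (R)-3-methylglutarate) | COC(=O)C[C@H](C)CC(=O)O | starting material
2 | methyl (3R)-5-hydroxy-3-methylpentanoate | COC(=O)C[C@H](C)CCO | intermediate
3 | methyl (3R)-3-methyl-5-oxopentanoate | COC(=O)C[C@H](C)CC=O | intermediate
4 | diethyl {2-[methoxy(methyl)amino]-2-oxoethyl}phosphonate | CCOP(=O)(CC(=O)N(C)OC)OCC | starting material
5 | methyl (3R,5E)-7-[methoxy(methyl)amino]-3-methyl-7-oxohept-5-enoate | CON(C)C(=O)/C=C/C[C@@H](C)CC(=O)OC | intermediate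
6 | 2-bromobenzene-1,4-diol | Oc1ccc(O)c(Br)c1 | starting material
7 | 2-bromo-1,4-bis(methoxymethoxy)benzene | COCOc1ccc(OCOC)c(Br)c1 | intermediate
8 | 2,4-dibromofuran | Brc1coc(Br)c1 | starting material
9 | [2,5-bis(methoxymethoxy)phenyl]lithium | [Li]c1cc(OCOC)ccc1OCOC | intermediate (not isolated)
10 | [2,5-bis(methoxymethoxy)phenyl]zinc chloride | Cl[Zn]c1cc(OCOC)ccc1OCOC | intermediate (not isolated)
11 | 4-bromo-2-[2,5-bis(methoxymethoxy)phenyl]furan | Brc1coc(-c2cc(OCOC)ccc2OCOC)c1 | intermediate
12 | 2-{5-[2,5-bis(methoxymethoxy)phenyl]furan-3-yl}-4,4,5,5-tetramethyl-1,3,2-dioxaborolane | CC1(C)OB(OC1(C)C)c1coc(-c2cc(OCOC)ccc2OCOC)c1 | intermediate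
13 | methyl (3R,5S)-5-{5-[2,5-bis(methoxymethoxy)phenyl]furan-3-yl}-7-[methoxy(methyl)amino]-3-methyl-7-oxoheptanoate | CON(C)C(=O)C[C@H](C[C@@H](C)CC(=O)OC)c1coc(-c2cc(OCOC)ccc2OCOC)c1 | intermediate
14 | methyl (3R,5S)-5-{5-[2,5-bis(methoxymethoxy)phenyl]furan-3-yl}-7-{[chlorobis(cyclopentadienyl)zirconio]oxy}-7-[methoxy(methyl)amino]-3-methylheptanoate (C7 epimers) | CON(C)C(O[Zr](Cl)(C1C=CC=C1)C1C=CC=C1)C[C@H](C[C@@H](C)CC(=O)OC)c1coc(-c2cc(OCOC)ccc2OCOC)c1 | intermediate (not isolated)
15 | methyl (3R,5S)-5-{5-[2,5-bis(methoxymethoxy)phenyl]furan-3-yl}-3-methyl-7-oxoheptanoate | O=CC[C@H](C[C@@H](C)CC(=O)OC)c1coc(-c2cc(OCOC)ccc2OCOC)c1 | intermediate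
16 | methyl (3R,5S)-5-{5-[2,5-bis(methoxymethoxy)phenyl]furan-3-yl}-3,8-dimethylnon-7-enoate | CC(C)=CC[C@H](C[C@@H](C)CC(=O)OC)c1coc(-c2cc(OCOC)ccc2OCOC)c1 | intermediate
17 | lithium (3R,5S)-5-{5-[2,5-bis(methoxymethoxy)phenyl]furan-3-yl}-3,8-dimethylnon-7-enoate | [Li+].CC(C)=CC[C@H](C[C@@H](C)CC(=O)[O-])c1coc(-c2cc(OCOC)ccc2OCOC)c1 | intermediate (not isolated)
18 | (3R,5S)-5-{5-[2,5-bis(methoxymethoxy)phenyl]furan-3-yl}-3,8-dimethylnon-7-enoic acid | CC(C)=CC[C@H](C[C@@H](C)CC(=O)O)c1coc(-c2cc(OCOC)ccc2OCOC)c1 | intermediate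
19 | trimethylsilyl (3R,5S)-5-{5-[2,5-bis(trimethylsilyloxy)phenyl]furan-3-yl}-3,8-dimethylnon-7-enoate | CC(C)=CC[C@H](C[C@@H](C)CC(=O)O[Si](C)(C)C)c1coc(-c2cc(O[Si](C)(C)C)ccc2O[Si](C)(C)C)c1 | intermediate (not isolated)
20 | (3R,5S)-5-[5-(2,5-dihydroxyphenyl)furan-3-yl]-3,8-dimethylnon-7-enoic acid | CC(C)=CC[C@H](C[C@@H](C)CC(=O)O)c1coc(-c2cc(O)ccc2O)c1 | target

Total step count: 11. Longest linear sequence: 8 steps (steps 4–11 from 6; the branch from 1 through steps 1–3 and 7–11 is equally long).

Steps most likely to fail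

Step 7. The insertion into the amide-type acceptor may be slow, protodeboronation of the furyl boronate may outrun transmetalation, or facial discrimination may be insufficient. The fallback replaces catalyst control by auxiliary control; it sets out from aldehyde 3 and bromofuran 11 and rejoins the route at aldehyde 15. Olefination of 3 with diethyl {2-oxo-2-[(4R)-2-oxo-4-phenyl-1,3-oxazolidin-3-yl]ethyl}phosphonate (LiCl, i-Pr2NEt, MeCN) should give methyl (3R,5E)-3-methyl-7-oxo-7-[(4R)-2-oxo-4-phenyl-1,3-oxazolidin-3-yl]hept-5-enoate F1. Bromine–lithium exchange on 11 (n-BuLi, THF, −78 °C) gives {5-[2,5-bis(methoxymethoxy)phenyl]furan-3-yl}lithium F2, which MgBr2·OEt2 converts into {5-[2,5-bis(methoxymethoxy)phenyl]furan-3-yl}magnesium bromide F3. With CuBr·SMe2 this reagent should add 1,4 to the magnesium-chelated s-cis imide F1 on the face away from the auxiliary phenyl group, which for the (4R) auxiliary corresponds to 5S, giving methyl (3R,5S)-5-{5-[2,5-bis(methoxymethoxy)phenyl]furan-3-yl}-3-methyl-7-oxo-7-[(4R)-2-oxo-4-phenyl-1,3-oxazolidin-3-yl]heptanoate F4. LiSEt (THF, 0 °C) cleaves the imide to methyl (3R,5S)-5-{5-[2,5-bis(methoxymethoxy)phenyl]furan-3-yl}-7-(ethylsulfanyl)-3-methyl-7-oxoheptanoate F5, and Fukuyama reduction (Et3SiH, Pd/C, acetone, rt) delivers 15.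

Step 11. Unmasking may trigger closure of the prenyl alkene onto furan C2′ (a six-membered ring), transfer of the methoxymethyl cation to the electron-rich rings, or air oxidation of the freed hydroquinone during work-up. The fallback exchanges the phenol protection before the alkene exists; it sets out from 13 and ends at target 20. HCl in MeOH (rt) on 13 should give methyl (3R,5S)-5-[5-(2,5-dihydroxyphenyl)furan-3-yl]-7-[methoxy(methyl)amino]-3-methyl-7-oxoheptanoate F6. TBSCl and imidazole (DMF) convert it into methyl (3R,5S)-5-(5-{2,5-bis[(tert-butyldimethylsilyl)oxy]phenyl}furan-3-yl)-7-[methoxy(methyl)amino]-3-methyl-7-oxoheptanoate F7. Cp2Zr(H)Cl then gives methyl (3R,5S)-5-(5-{2,5-bis[(tert-butyldimethylsilyl)oxy]phenyl}furan-3-yl)-3-methyl-7-oxoheptanoate F8, and the isopropylidene Wittig reaction gives methyl (3R,5S)-5-(5-{2,5-bis[(tert-butyldimethylsilyl)oxy]phenyl}furan-3-yl)-3,8-dimethylnon-7-enoate F9. Finally LiOH in degassed THF/MeOH/H2O under argon removes both aryl silyl ethers and the methyl ester in one operation, and acidification in the presence of Na2S2O4 gives 20 without any late acid-mediated step.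

Step 5. Site selectivity in the oxidative addition may be lost, giving coupling at C4 or at both C–Br bonds of 8. The fallback reverses the polarity of the coupling; it sets out from aryllithium 9 and dibromofuran 8 and returns at 11. Quenching 9 with I2 gives 2-iodo-1,4-bis(methoxymethoxy)benzene F10. Bromine–lithium exchange of 8 (n-BuLi, Et2O, −78 °C) should occur at the α-position to give (4-bromofuran-2-yl)lithium F11, which ZnCl2 converts into (4-bromofuran-2-yl)zinc chloride F12. Negishi coupling of F12 with F10 (Pd(PPh3)4, THF, rt) should engage only the C–I bond and give 11.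

Further compounds
F1 | step 7 | methyl (3R,5E)-3-methyl-7-oxo-7-[(4R)-2-oxo-4-phenyl-1,3-oxazolidin-3-yl]hept-5-enoate | COC(=O)C[C@H](C)C/C=C/C(=O)N1[C@H](c2ccccc2)COC1=O
F2 | step 7 | {5-[2,5-bis(methoxymethoxy)phenyl]furan-3-yl}lithium | [Li]c1coc(-c2cc(OCOC)ccc2OCOC)c1
F3 | step 7 | {5-[2,5-bis(methoxymethoxy)phenyl]furan-3-yl}magnesium bromide | Br[Mg]c1coc(-c2cc(OCOC)ccc2OCOC)c1
F4 | step 7 | methyl (3R,5S)-5-{5-[2,5-bis(methoxymethoxy)phenyl]furan-3-yl}-3-methyl-7-oxo-7-[(4R)-2-oxo-4-phenyl-1,3-oxazolidin-3-yl]heptanoate | COC(=O)C[C@H](C)C[C@@H](CC(=O)N1[C@H](c2ccccc2)COC1=O)c1coc(-c2cc(OCOC)ccc2OCOC)c1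
F5 | step 7 | methyl (3R,5S)-5-{5-[2,5-bis(methoxymethoxy)phenyl]furan-3-yl}-7-(ethylsulfanyl)-3-methyl-7-oxoheptanoate | CCSC(=O)C[C@H](C[C@@H](C)CC(=O)OC)c1coc(-c2cc(OCOC)ccc2OCOC)c1
F6 | step 11 | methyl (3R,5S)-5-[5-(2,5-dihydroxyphenyl)furan-3-yl]-7-[methoxy(methyl)amino]-3-methyl-7-oxoheptanoate | CON(C)C(=O)C[C@H](C[C@@H](C)CC(=O)OC)c1coc(-c2cc(O)ccc2O)c1
F7 | step 11 | methyl (3R,5S)-5-(5-{2,5-bis[(tert-butyldimethylsilyl)oxy]phenyl}furan-3-yl)-7-[methoxy(methyl)amino]-3-methyl-7-oxoheptanoate | CON(C)C(=O)C[C@H](C[C@@H](C)CC(=O)OC)c1coc(-c2cc(O[Si](C)(C)C(C)(C)C)ccc2O[Si](C)(C)C(C)(C)C)c1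
F8 | step 11 | methyl (3R,5S)-5-(5-{2,5-bis[(tert-butyldimethylsilyl)oxy]phenyl}furan-3-yl)-3-methyl-7-oxoheptanoate | O=CC[C@H](C[C@@H](C)CC(=O)OC)c1coc(-c2cc(O[Si](C)(C)C(C)(C)C)ccc2O[Si](C)(C)C(C)(C)C)c1
F9 | step 11 | methyl (3R,5S)-5-(5-{2,5-bis[(tert-butyldimethylsilyl)oxy]phenyl}furan-3-yl)-3,8-dimethylnon-7-enoate | CC(C)=CC[C@H](C[C@@H](C)CC(=O)OC)c1coc(-c2cc(O[Si](C)(C)C(C)(C)C)ccc2O[Si](C)(C)C(C)(C)C)c1
F10 | step 5 | 2-iodo-1,4-bis(methoxymethoxy)benzene | COCOc1ccc(OCOC)c(I)c1
F11 | step 5 | (4-bromofuran-2-yl)lithium | [Li]c1cc(Br)co1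
F12 | step 5 | (4-bromofuran-2-yl)zinc chloride | Cl[Zn]c1cc(Br)co1
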